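**Plan**

- Retrosynthetic cuts, in order: the lactone bond C11–C12 (C12 comes from CO, C11≡C13 is an ethynyl group on C7); C3–C4 of the ten-membered ring; the C8 ester; C6–C7 (allenylzinc plus ynal). The East mesylate 12 comes from (R)-linalool, the West ynal 15 from 2-butyne-1,4-diol.
- Forward: 12 and 15 are joined at C6–C7. The Z-alkenyl iodide and E-enal are then unveiled and C8 is esterified. The ten-membered carbocycle is closed at C3–C4 (Nozaki–Hiyama–Kishi) and oxidised to the dienone. The lactone ring is closed last by cyclocarbonylation.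
- Stereochemistry: C10 comes from (R)-linalool and C8 from L-proline α-aminoxylation. C7 is set by Felkin–Anh alkynylation and then inverted with chirality transfer in the allenylzinc addition, which also sets C6 (anti). C1=C2 (E) comes from cross-metathesis, C4=C5 (Z) from O6-directed trans-hydroalumination, and the acyl centre from (R)-2-methylbutanoic acid.
- Enabling feature: on the ten-membered ring, O6 (on C6) and the ethynyl group C11≡C13 (on C7) are vicinal and trans, i.e. homopropargylic. An O6–C(=O)–Pd unit therefore reaches C11 by 5-exo-dig insertion and gives the trans-fused five-membered lactone. O8 carries the ester, and O10 or O15 could only close seven- or eight-membered rings. The alkyne carries a temporary SiMe3 group from step 8 to step 20.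

Key step: step 21

Remark: positions follow germacrane numbering (ring C1–C10, lactone C11–C13, C14 = methyl on C10, C15 = CH2OH on C4); 27 is drawn as the open hydroxy enone although it may equilibrate with its O6/C3 hemiketal.

**Route**

Step 1
Reactants: 1 (R)-(−)-linalool
Product: 2 (R)-linalool triethylsilyl ether
Conditions: TESOTf, 2,6-lutidine, CH2Cl2, −78 to 0 °C
Reagents that add atoms: triethylsilyl trifluoromethanesulfonate, CC[Si](CC)(CC)OS(=O)(=O)C(F)(F)F
Why: Silyl ether formation on the tertiary allylic alcohol masks O10, so that the aldehyde made next stays open-chain, and leaves the C10 centre of the chiral pool untouched.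

Step 2
Reactants: 2 (R)-linalool triethylsilyl ether
Product: 3 (4R)-4-methyl-4-(triethylsilyloxy)hex-5-enal
Conditions: O3 (1 equiv, Sudan red 7B end point), CH2Cl2–MeOH, −78 °C; then Me2S
Reagents that add atoms: ozone, [O-][O+]=O
Why: Ozonolysis with reductive work-up should cleave the electron-rich trisubstituted alkene selectively over the hindered monosubstituted vinyl group when ozone uptake is stopped at one equivalent.

Step 3
Reactants: 3 (4R)-4-methyl-4-(triethylsilyloxy)hex-5-enal
Product: 5 (2R,4R)-2-(phenylaminooxy) alcohol, via α-aminooxy aldehyde 4 (not isolated)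
Conditions: PhNO, L-proline (20 mol %), CHCl3, 4 °C; then NaBH4, EtOH, 0 °C
Reagents that add atoms: nitrosobenzene, O=Nc1ccccc1
Why: Proline-catalysed α-aminoxylation (enamine catalysis, O-selective nitroso aldol) should set C8 as R under catalyst control (L-proline gives the (R)-α-oxy aldehyde), and in situ borohydride reduction traps the labile aldehyde 4.

Step 4
Reactants: 5 (2R,4R)-2-(phenylaminooxy) alcohol
Product: 6 (2R,4R)-4-methyl-4-(triethylsilyloxy)hex-5-ene-1,2-diol
Conditions: Zn, AcOH, THF, rt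
Reagents that add atoms: none
Why: Reductive N–O cleavage with zinc in acetic acid should free the 1,2-diol without touching the alkene or the tertiary silyl ether.

Step 5
Reactants: 6 (2R,4R)-4-methyl-4-(triethylsilyloxy)hex-5-ene-1,2-diol
Product: 7 (3R,5R)-3-methyl-3,5,6-tris(triethylsilyloxy)hex-1-ene
Conditions: TESCl, imidazole, DMF, 0 °C to rt
Reagents that add atoms: chlorotriethylsilane, CC[Si](Cl)(CC)CC
Why: Standard silyl ether formation on the primary and secondary hydroxyls gives a primary ether that step 7 can oxidise directly.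

Step 6
Reactants: 7 (3R,5R)-3-methyl-3,5,6-tris(triethylsilyloxy)hex-1-ene; 8 methyl acrylate
Product: 9 methyl (2E,4R,6R)-4-methyl-4,6,7-tris(triethylsilyloxy)hept-2-enoate
Conditions: second-generation Hoveyda–Grubbs catalyst RuCl2(H2IMes)(=CH-C6H4-2-OiPr) (5 mol %), excess 8, toluene, 70 °C
Reagents that add atoms: none
Why: Cross-metathesis of the hindered vinyl group with an electron-poor acrylate should be selective (neither partner homodimerises readily) and E-selective, which fixes the C1=C2 geometry and brings in C3.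

Step 7
Reactants: 9 methyl (2E,4R,6R)-4-methyl-4,6,7-tris(triethylsilyloxy)hept-2-enoate
Product: 10 methyl (2E,4R,6R)-4-methyl-7-oxo-4,6-bis(triethylsilyloxy)hept-2-enoate
Conditions: (COCl)2, DMSO, CH2Cl2, −78 to −40 °C; then Et3N
Reagents that add atoms: none
Why: Under Swern conditions a primary triethylsilyl ether is cleaved and oxidised while secondary and tertiary ones survive, so the α-silyloxy aldehyde should form directly and without epimerisation at low temperature.

Step 8
Reactants: 10 methyl (2E,4R,6R)-4-methyl-7-oxo-4,6-bis(triethylsilyloxy)hept-2-enoate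
Product: 11 (7S)-propargylic alcohol (7,8-anti)
Conditions: Me3SiC≡CH, n-BuLi, THF, −78 °C; ClTi(OiPr)3; then 10, −78 to −30 °C
Reagents that add atoms: ethynyltrimethylsilane, C#C[Si](C)(C)C
Why: Addition of the alkynyltitanium reagent to the α-silyloxy aldehyde should follow the Felkin–Anh (non-chelation) model and give the C7/C8 anti propargylic alcohol (C7 = S), the enoate being left alone at low temperature.

Step 9
Reactants: 11 (7S)-propargylic alcohol
Product: 12 (7S)-propargylic mesylate (East fragment)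
Conditions: MsCl, Et3N, CH2Cl2, −78 to −20 °C
Reagents that add atoms: methanesulfonyl chloride, CS(=O)(=O)Cl
Why: Sulfonylation of the propargylic alcohol with retention gives the leaving group needed for the stereospecific zincation in step 12.

Step 10
Reactants: 13 2-butyne-1,4-diol
Product: 14 4-(tert-butyldiphenylsilyloxy)but-2-yn-1-ol
Conditions: TBDPSCl, imidazole, DMF, 0 °C (diol in excess)
Reagents that add atoms: tert-butyl(chloro)diphenylsilane, CC(C)(C)[Si](Cl)(c1ccccc1)c1ccccc1
Why: Statistical monosilylation of the symmetric diol used in excess gives the robust C15 protecting group.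

Step 11
Reactants: 14 4-(tert-butyldiphenylsilyloxy)but-2-yn-1-ol
Product: 15 4-(tert-butyldiphenylsilyloxy)but-2-ynal (West fragment)
Conditions: MnO2, CH2Cl2, rt
Reagents that add atoms: none
Why: Manganese dioxide oxidation of a propargylic alcohol gives the ynal without over-oxidation.

Step 12
Reactants: 12 (7S)-propargylic mesylate; 15 4-(tert-butyldiphenylsilyloxy)but-2-ynal
Product: 17 homopropargylic alcohol (C6–C7 coupled ester), via allenylzinc reagent 16 (not isolated)
Conditions: Pd(OAc)2 (5 mol %), PPh3 (5 mol %), Et2Zn (3 equiv), THF, −78 to −20 °C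
Reagents that add atoms: none
Why: In this Marshall–Tamaru propargylation, zerovalent palladium displaces the mesylate anti SN2′ and Et2Zn transmetalates to allenylzinc 16, which adds to the ynal through a cyclic SE2′ transition state; C7 should form with net inversion (chirality transfer) and C6 anti to the C8 branch under reagent control, and an ynal is used so that no C–I bond is exposed to the palladium catalyst.

Step 13
Reactants: 17 homopropargylic alcohol
Product: 19 (Z)-alkenyl iodide diol, via oxaaluminacycle 18 (not isolated)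
Conditions: NaAlH2(OCH2CH2OMe)2, THF, 0 °C to rt; then I2, −78 to 0 °C
Reagents that add atoms: iodine, [I][I]
Why: The O6 alkoxide should direct trans-hydroalumination of C4≡C5 (hydride to C5, aluminium to C4 in 18) and iodinolysis with retention then gives the Z-alkenyl iodide, while the same hydride reduces the enoate to the E-allylic alcohol and leaves the silylalkyne, only homopropargylic to O6, untouched.

Step 14
Reactants: 19 (Z)-alkenyl iodide diol
Product: 20 hydroxy enal
Conditions: TEMPO (cat.), PhI(OAc)2, CH2Cl2, rt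
Reagents that add atoms: none
Why: Oxoammonium-mediated oxidation should be selective for the primary allylic alcohol over the hindered secondary C6 alcohol and give the E-enal at C3.

Step 15
Reactants: 20 hydroxy enal
Product: 21 C6 tert-butyldimethylsilyl ether
Conditions: TBSOTf, 2,6-lutidine, CH2Cl2, −78 °C
Reagents that add atoms: tert-butyldimethylsilyl trifluoromethanesulfonate, CC(C)(C)[Si](C)(C)OS(=O)(=O)C(F)(F)F
Why: Silyl ether formation masks O6 during the C8 acylation and the C3 oxidation.

Step 16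
Reactants: 21 C6 tert-butyldimethylsilyl ether
Product: 22 C8 alcohol
Conditions: HF·pyridine, pyridine, THF, 0 °C
Reagents that add atoms: none
Why: Graded silyl lability should allow buffered HF·pyridine to cleave the secondary triethylsilyl ether at C8 while the tertiary triethylsilyl, tert-butyldimethylsilyl and tert-butyldiphenylsilyl ethers and the C-silyl group remain.

Step 17
Reactants: 22 C8 alcohol; 23 (R)-2-methylbutanoic acid
Product: 24 C8 (R)-2-methylbutanoate
Conditions: DIC, DMAP, CH2Cl2, 0 °C to rt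
Reagents that add atoms: none
Why: Steglich esterification of the only free hydroxyl installs the side chain without epimerising the non-activated α-centre; 22 is used at once so that acylation outruns oxa-Michael addition of O8 to the enal.

Step 18
Reactants: 24 C8 (R)-2-methylbutanoate
Product: 25 ten-membered allylic alcohol (C3 epimers)
Conditions: CrCl2 (10 equiv), NiCl2 (cat.), DMSO–THF, rt, 0.002 M, slow addition
Reagents that add atoms: none
Why: The Nozaki–Hiyama–Kishi reaction (nickel-catalysed, chromium-mediated addition of the C4 alkenyl iodide to the C3 aldehyde) at high dilution should close the carbocycle at C3–C4 with retention of the Z geometry; the ester and the silylated alkyne are tolerated and both C3 epimers converge in step 19.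

Step 19
Reactants: 25 ten-membered allylic alcohol
Product: 26 cross-conjugated dienone
Conditions: Dess–Martin periodinane, CH2Cl2, 0 °C
Reagents that add atoms: none
Why: Dess–Martin oxidation of the doubly allylic alcohol should give the C3 ketone under near-neutral conditions without moving either double bond.

Step 20
Reactants: 26 cross-conjugated dienone
Product: 27 ethynyl triol
Conditions: Bu4NF, AcOH (1:1), THF, 0 °C to rt
Reagents that add atoms: none
Why: Buffered fluoride should remove the three O-silyl groups and the alkynyl SiMe3 group in one operation, the acetic acid suppressing the 8→6 acyl shift and conjugate additions that free alkoxides could cause.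

Step 21
Reactants: 27 ethynyl triol
Product: 30 target lactone CNP0232405.1, via alkoxycarbonylpalladium complex 28 (not isolated), via alkenylpalladium complex 29 (not isolated)
Conditions: PdCl2 (10 mol %), SnCl2 (10 mol %), PPh3 (20 mol %), CO (7 atm), MeCN, 75 °C
Reagents that add atoms: carbon monoxide, [C-]#[O+]
Why: Under CO the PdCl2/SnCl2/PPh3 system gives a divalent palladium carbonyl to which O6–H adds, forming alkoxycarbonylpalladium 28; the C11≡C13 triple bond then inserts syn into the Pd–C12 bond, which makes the C11–C12 bond and gives alkenylpalladium 29, and protonolysis of C13–Pd by the HCl released leaves the exocyclic methylene and returns the catalyst. The closest known reaction type is the palladium-catalysed cyclocarbonylation of 3-butyn-1-ols, trans-2-ethynylcycloalkanols included, to α-methylene-γ-butyrolactones. The lactone ring (O6, C6, C7, C11, C12) closes in the 5-exo-dig mode. No new stereocentre arises: the trans ring fusion follows from the C6 and C7 centres set in step 12, which the step does not touch. The step needs site selectivity among three hydroxyls and attachment of C12 to the internal alkyne carbon; only O6 is homopropargylic to the ethynyl group (O10 and O15 would need seven- and eight-membered rings and their alkoxycarbonyl complexes revert), O8 is blocked by the ester that the target carries anyway, and the tether length forces C12 onto C11.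

**Compound list**

1 | (R)-(−)-linalool, (3R)-3,7-dimethylocta-1,6-dien-3-ol | C=C[C@](C)(O)CCC=C(C)C | starting material
2 | (3R)-3,7-dimethyl-3-(triethylsilyloxy)octa-1,6-diene | C=C[C@](C)(O[Si](CC)(CC)CC)CCC=C(C)C | intermediate
3 | (4R)-4-methyl-4-(triethylsilyloxy)hex-5-enal | C=C[C@](C)(O[Si](CC)(CC)CC)CCC=O | intermediate
4 | (2R,4R)-4-methyl-2-(phenylaminooxy)-4-(triethylsilyloxy)hex-5-enal | C=C[C@](C)(O[Si](CC)(CC)CC)C[C@@H](ONc1ccccc1)C=O | intermediate
5 | (2R,4R)-4-methyl-2-(phenylaminooxy)-4-(triethylsilyloxy)hex-5-en-1-ol | C=C[C@](C)(O[Si](CC)(CC)CC)C[C@@H](ONc1ccccc1)CO | intermediate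
6 | (2R,4R)-4-methyl-4-(triethylsilyloxy)hex-5-ene-1,2-diol | C=C[C@](C)(O[Si](CC)(CC)CC)C[C@@H](O)CO | intermediate
7 | (3R,5R)-3-methyl-3,5,6-tris(triethylsilyloxy)hex-1-ene | C=C[C@](C)(O[Si](CC)(CC)CC)C[C@@H](O[Si](CC)(CC)CC)CO[Si](CC)(CC)CC | intermediate
8 | methyl acrylate | C=CC(=O)OC | starting material
9 | methyl (2E,4R,6R)-4-methyl-4,6,7-tris(triethylsilyloxy)hept-2-enoate | COC(=O)/C=C/[C@](C)(O[Si](CC)(CC)CC)C[C@@H](O[Si](CC)(CC)CC)CO[Si](CC)(CC)CC | intermediate
10 | methyl (2E,4R,6R)-4-methyl-7-oxo-4,6-bis(triethylsilyloxy)hept-2-enoate | COC(=O)/C=C/[C@](C)(O[Si](CC)(CC)CC)C[C@@H](O[Si](CC)(CC)CC)C=O | intermediate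
11 | methyl (2E,4R,6R,7S)-7-hydroxy-4-methyl-4,6-bis(triethylsilyloxy)-9-(trimethylsilyl)non-2-en-8-ynoate | COC(=O)/C=C/[C@](C)(O[Si](CC)(CC)CC)C[C@@H](O[Si](CC)(CC)CC)[C@@H](O)C#C[Si](C)(C)C | intermediate
12 | methyl (2E,4R,6R,7S)-4-methyl-7-(methylsulfonyloxy)-4,6-bis(triethylsilyloxy)-9-(trimethylsilyl)non-2-en-8-ynoate | COC(=O)/C=C/[C@](C)(O[Si](CC)(CC)CC)C[C@@H](O[Si](CC)(CC)CC)[C@@H](OS(C)(=O)=O)C#C[Si](C)(C)C | intermediate
13 | 2-butyne-1,4-diol | OCC#CCO | starting material
14 | 4-(tert-butyldiphenylsilyloxy)but-2-yn-1-ol | OCC#CCO[Si](c1ccccc1)(c1ccccc1)C(C)(C)C | intermediate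
15 | 4-(tert-butyldiphenylsilyloxy)but-2-ynal | O=CC#CCO[Si](c1ccccc1)(c1ccccc1)C(C)(C)C | intermediate
16 | allenyl(ethyl)zinc reagent: methyl (2E,4R,6R)-9-(ethylzincio)-4-methyl-4,6-bis(triethylsilyloxy)-9-(trimethylsilyl)nona-2,7,8-trienoate, allene axis as drawn | COC(=O)/C=C/[C@](C)(O[Si](CC)(CC)CC)C[C@@H](O[Si](CC)(CC)CC)C([H])=[C@]=C([Zn]CC)[Si](C)(C)C | intermediate
17 | methyl (2E,4R,6R,7S,8S)-11-(tert-butyldiphenylsilyloxy)-8-hydroxy-4-methyl-4,6-bis(triethylsilyloxy)-7-[(trimethylsilyl)ethynyl]undec-2-en-9-ynoate | COC(=O)/C=C/[C@](C)(O[Si](CC)(CC)CC)C[C@@H](O[Si](CC)(CC)CC)[C@@H](C#C[Si](C)(C)C)[C@H](O)C#CCO[Si](c1ccccc1)(c1ccccc1)C(C)(C)C | intermediate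
18 | sodium oxaaluminacycle from O6-directed trans-hydroalumination of 17 (Al bound to O6 and C4, C3 as aluminium alkoxide, 2-methoxyethoxy ligands) | [Na+].COCCO[Al](OCCOC)OC/C=C/[C@](C)(O[Si](CC)(CC)CC)C[C@@H](O[Si](CC)(CC)CC)[C@@H](C#C[Si](C)(C)C)[C@@H]1O[Al-](OCCOC)(OCCOC)C(CO[Si](c2ccccc2)(c2ccccc2)C(C)(C)C)=C1 | intermediate
19 | (2E,4R,6R,7S,8S,9Z)-11-(tert-butyldiphenylsilyloxy)-10-iodo-4-methyl-4,6-bis(triethylsilyloxy)-7-[(trimethylsilyl)ethynyl]undeca-2,9-diene-1,8-diol | OC/C=C/[C@](C)(O[Si](CC)(CC)CC)C[C@@H](O[Si](CC)(CC)CC)[C@@H](C#C[Si](C)(C)C)[C@H](O)/C=C(\I)CO[Si](c1ccccc1)(c1ccccc1)C(C)(C)C | intermediate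
20 | (2E,4R,6R,7S,8S,9Z)-11-(tert-butyldiphenylsilyloxy)-8-hydroxy-10-iodo-4-methyl-4,6-bis(triethylsilyloxy)-7-[(trimethylsilyl)ethynyl]undeca-2,9-dienal | O=C/C=C/[C@](C)(O[Si](CC)(CC)CC)C[C@@H](O[Si](CC)(CC)CC)[C@@H](C#C[Si](C)(C)C)[C@H](O)/C=C(\I)CO[Si](c1ccccc1)(c1ccccc1)C(C)(C)C | intermediate
21 | (2E,4R,6R,7R,8S,9Z)-8-(tert-butyldimethylsilyloxy)-11-(tert-butyldiphenylsilyloxy)-10-iodo-4-methyl-4,6-bis(triethylsilyloxy)-7-[(trimethylsilyl)ethynyl]undeca-2,9-dienal | O=C/C=C/[C@](C)(O[Si](CC)(CC)CC)C[C@@H](O[Si](CC)(CC)CC)[C@@H](C#C[Si](C)(C)C)[C@H](O[Si](C)(C)C(C)(C)C)/C=C(\I)CO[Si](c1ccccc1)(c1ccccc1)C(C)(C)C | intermediate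
22 | (2E,4R,6R,7R,8S,9Z)-8-(tert-butyldimethylsilyloxy)-11-(tert-butyldiphenylsilyloxy)-6-hydroxy-10-iodo-4-methyl-4-(triethylsilyloxy)-7-[(trimethylsilyl)ethynyl]undeca-2,9-dienal | O=C/C=C/[C@](C)(O[Si](CC)(CC)CC)C[C@@H](O)[C@@H](C#C[Si](C)(C)C)[C@H](O[Si](C)(C)C(C)(C)C)/C=C(\I)CO[Si](c1ccccc1)(c1ccccc1)C(C)(C)C | intermediate
23 | (R)-2-methylbutanoic acid | CC[C@@H](C)C(=O)O | starting material
24 | (2E,4R,6R,7R,8S,9Z)-8-(tert-butyldimethylsilyloxy)-11-(tert-butyldiphenylsilyloxy)-10-iodo-4-methyl-1-oxo-4-(triethylsilyloxy)-7-[(trimethylsilyl)ethynyl]undeca-2,9-dien-6-yl (2R)-2-methylbutanoate | O=C/C=C/[C@](C)(O[Si](CC)(CC)CC)C[C@@H](OC(=O)[C@H](C)CC)[C@@H](C#C[Si](C)(C)C)[C@H](O[Si](C)(C)C(C)(C)C)/C=C(\I)CO[Si](c1ccccc1)(c1ccccc1)C(C)(C)C | intermediate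
25 | (2E,4R,6R,7R,8R,9Z)-8-(tert-butyldimethylsilyloxy)-10-[(tert-butyldiphenylsilyloxy)methyl]-1-hydroxy-4-methyl-4-(triethylsilyloxy)-7-[(trimethylsilyl)ethynyl]cyclodeca-2,9-dien-6-yl (2R)-2-methylbutanoate, both C1 epimers | OC1/C=C/[C@](C)(O[Si](CC)(CC)CC)C[C@@H](OC(=O)[C@H](C)CC)[C@@H](C#C[Si](C)(C)C)[C@H](O[Si](C)(C)C(C)(C)C)/C=C\1CO[Si](c1ccccc1)(c1ccccc1)C(C)(C)C | intermediate
26 | (2E,4R,6R,7R,8R,9Z)-8-(tert-butyldimethylsilyloxy)-10-[(tert-butyldiphenylsilyloxy)methyl]-4-methyl-1-oxo-4-(triethylsilyloxy)-7-[(trimethylsilyl)ethynyl]cyclodeca-2,9-dien-6-yl (2R)-2-methylbutanoate | O=C1/C=C/[C@](C)(O[Si](CC)(CC)CC)C[C@@H](OC(=O)[C@H](C)CC)[C@@H](C#C[Si](C)(C)C)[C@H](O[Si](C)(C)C(C)(C)C)/C=C\1CO[Si](c1ccccc1)(c1ccccc1)C(C)(C)C | intermediate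
27 | (2E,4R,6R,7S,8R,9Z)-7-ethynyl-4,8-dihydroxy-10-(hydroxymethyl)-4-methyl-1-oxocyclodeca-2,9-dien-6-yl (2R)-2-methylbutanoate | O=C1/C=C/[C@](C)(O)C[C@@H](OC(=O)[C@H](C)CC)[C@@H](C#C)[C@H](O)/C=C\1CO | intermediate
28 | chloro(alkoxycarbonyl)palladium complex of 27 at O6 (divalent palladium; PPh3 and SnCl3 ligands not drawn) | O=C1/C=C/[C@](C)(O)C[C@@H](OC(=O)[C@H](C)CC)[C@@H](C#C)[C@H](OC(=O)[Pd]Cl)/C=C\1CO | intermediate
29 | (Z)-alkenylpalladium chloride with the lactone closed, Pd on C13 cis to C12 (divalent palladium; ligands not drawn) | Cl[Pd]/C=C1\C(=O)O[C@@H]2/C=C(/CO)C(=O)/C=C/[C@](C)(O)C[C@@H](OC(=O)[C@H](C)CC)[C@@H]12 | intermediate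
30 | CNP0232405.1, (3aR,4R,6R,7E,10Z,11aR)-6-hydroxy-10-(hydroxymethyl)-6-methyl-3-methylidene-2,9-dioxo-2,3,3a,4,5,6,9,11a-octahydrocyclodeca[b]furan-4-yl (2R)-2-methylbutanoate | C=C1C(=O)O[C@@H]2/C=C(/CO)C(=O)/C=C/[C@](C)(O)C[C@@H](OC(=O)[C@H](C)CC)[C@@H]12 | target

**Step count and risks**

Total step count: 21. Longest linear sequence: 19 (steps 1–9, then 12–21); the West fragment takes steps 10–11.

Steps most likely to fail:

1. Step 21. Site selectivity may be lost in three ways: an 8→6 acyl shift followed by lactonisation through O8, resting of O6 in the O6/C3 hemiketal, or palladium/tin activation of the free allylic alcohols. The fallback still takes the lactone carbonyl from CO but through an alkenyl halide; it sets out from 26 and comes back at 30. C-Desilylation of the alkyne (AgNO3, 2,6-lutidine, acetone–water) should give the terminal alkyne F1. Bromoboration with B-bromo-9-borabicyclo[3.3.1]nonane and protonolysis with AcOH should give the 2-bromo-1-alkene F2. HF·pyridine should remove the three O-silyl groups to give the bromo triol F3. Carbonylative lactonisation (Pd(PPh3)4, CO 1 atm, Et3N, MeCN, 60 °C; oxidative addition into C11–Br, CO insertion, capture of the acyl by O6–H) should then give 30.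

2. Step 18. Intermolecular coupling (oligomers) or simple reduction of the C–I bond may win over closure of the strained ten-membered ring. The fallback sets out from 24 and comes back at 26, so that step 19 is not needed. Pinnick oxidation (NaClO2, NaH2PO4, 2-methyl-2-butene) should give the enoic acid F4. Iodine–tin exchange with (Me3Sn)2 and Pd(PPh3)4 should give the alkenylstannane F5. 1-Chloro-N,N,2-trimethylpropenylamine should give the acid chloride F6. Intramolecular Stille acylation (Pd2(dba)3, P(2-furyl)3, high dilution) should close the ring directly to the dienone 26.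

3. Step 12. Facial selectivity at the aldehyde (anti versus syn at C6) may be poor, because the alkynyl substituent of 15 is sterically small. The fallback sets out from 17, obtained as a C6 epimer mixture, and comes back at 17. Dess–Martin oxidation should give the ynone F7, and Noyori transfer hydrogenation with RuCl[(S,S)-TsDPEN](p-cymene) and HCO2H/Et3N should then set C6 under catalyst control.

**Further compounds**

F1 | step 21 | 26 without the alkynyl SiMe3 group (terminal alkyne) | O=C1/C=C/[C@](C)(O[Si](CC)(CC)CC)C[C@@H](OC(=O)[C@H](C)CC)[C@@H](C#C)[C@H](O[Si](C)(C)C(C)(C)C)/C=C\1CO[Si](c1ccccc1)(c1ccccc1)C(C)(C)C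
F2 | step 21 | 2-bromo-1-alkene (1-bromovinyl group on C7), O-silyl groups in place | O=C1/C=C/[C@](C)(O[Si](CC)(CC)CC)C[C@@H](OC(=O)[C@H](C)CC)[C@@H](C(Br)=C)[C@H](O[Si](C)(C)C(C)(C)C)/C=C\1CO[Si](c1ccccc1)(c1ccccc1)C(C)(C)C
F3 | step 21 | bromo triol (1-bromovinyl group on C7, O6, O10 and O15 free) | O=C1/C=C/[C@](C)(O)C[C@@H](OC(=O)[C@H](C)CC)[C@@H](C(Br)=C)[C@H](O)/C=C\1CO
F4 | step 18 | enoic acid from 24 (C3 as CO2H) | OC(=O)/C=C/[C@](C)(O[Si](CC)(CC)CC)C[C@@H](OC(=O)[C@H](C)CC)[C@@H](C#C[Si](C)(C)C)[C@H](O[Si](C)(C)C(C)(C)C)/C=C(\I)CO[Si](c1ccccc1)(c1ccccc1)C(C)(C)C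
F5 | step 18 | alkenyl(trimethyl)stannane acid (SnMe3 on C4) | OC(=O)/C=C/[C@](C)(O[Si](CC)(CC)CC)C[C@@H](OC(=O)[C@H](C)CC)[C@@H](C#C[Si](C)(C)C)[C@H](O[Si](C)(C)C(C)(C)C)/C=C(\[Sn](C)(C)C)CO[Si](c1ccccc1)(c1ccccc1)C(C)(C)C
F6 | step 18 | acid chloride of F5 | ClC(=O)/C=C/[C@](C)(O[Si](CC)(CC)CC)C[C@@H](OC(=O)[C@H](C)CC)[C@@H](C#C[Si](C)(C)C)[C@H](O[Si](C)(C)C(C)(C)C)/C=C(\[Sn](C)(C)C)CO[Si](c1ccccc1)(c1ccccc1)C(C)(C)C
F7 | step 12 | ynone from 17 (C6 ketone) | COC(=O)/C=C/[C@](C)(O[Si](CC)(CC)CC)C[C@@H](O[Si](CC)(CC)CC)[C@@H](C#C[Si](C)(C)C)C(=O)C#CCO[Si](c1ccccc1)(c1ccccc1)C(C)(C)C
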